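**Retrosynthetic overview**
1. Target ⇐ tricyclic 2-isoxazoline (the C2 ketone and C1′ carbinol are masked as C=N–O) by N–O cleavage, after C6 allylic hydroxylation and the two acylations.
2. Isoxazoline ⇐ α-acyloxy nitrile oxide and a (Z)-propenyl group on a trans-2,3-disubstituted methylenecyclohexane; one intramolecular cycloaddition closes the cyclopentane (C2–C3) and the isoxazoline (O–C1′) together and sets C3 and C1′.
3. Cycloaddition precursor ⇐ (R)-cryptone + (Z)-propenyl cuprate + glyoxal mono(dimethyl acetal) (conjugate addition/syn-aldol sets C3a, C7a, C1), then C=O → C=CH2, acylation, acetal → oxime.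
4. (R)-Cryptone ⇐ isovaleraldehyde + methyl vinyl ketone (organocatalytic Michael/aldol condensation sets C4).
5. Ring order: cyclohexane (step 1), then cyclopentane and isoxazoline together (step 6), then the isoxazoline is opened (step 9).

Assumption: the 2-methylbutanoate is (R) as read from the SMILES, and (R)-2-methylbutanoic acid and (E)-3-methylpent-2-enoic acid are bought as catalogue compounds.
Locants used in names: hydrindane numbering of the target (C1 CH–O-acyl, C2 C=O, C3 CH–side chain, C3a, C4 CH–iPr, C5, C6 CH–O-enoate, C7 C=CH2, C7a; C1′ = carbinol carbon).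

**Step 1**
Reactants: 1 3-methylbutanal; 2 but-3-en-2-one
Product: 4 (4R)-4-(propan-2-yl)cyclohex-2-en-1-one [(R)-cryptone], via keto aldehyde 3 (not isolated)
Conditions: (R)-diphenylprolinol TMS ether (5 mol %), ethyl 3,4-dihydroxybenzoate (20 mol %), neat, 4 °C; then LiOH (0.2 equiv), i-PrOH, rt (one pot)
Reagents that add atoms: none
Why: Enamine-catalysed asymmetric Michael addition of the aldehyde to the enone sets the isopropyl-bearing centre (C4 of the target) as R by attack on the unshielded enamine face (the R catalyst is chosen by analogy with the known sense of induction), and the 1,5-keto aldehyde then closes by intramolecular aldol condensation without touching that centre.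

**Step 2**
Reactants: 4 (R)-cryptone; 5 (Z)-1-bromoprop-1-ene; 6 2,2-dimethoxyacetaldehyde
Product: 11 (2R,3R,4R)-2-[(1R)-1-hydroxy-2,2-dimethoxyethyl]-4-(propan-2-yl)-3-[(1Z)-prop-1-en-1-yl]cyclohexan-1-one, via (Z)-prop-1-enyllithium 7 (not isolated), via lithium dipropenylcuprate 8 (not isolated), via lithium enolate 9 (not isolated), via titanium enolate 10 (not isolated)
Conditions: 5 (2.2 equiv), t-BuLi (4.4 equiv), Et2O, −78 °C; CuI (1.1 equiv), Me2S, −78 → −40 °C; 4, −78 °C; ClTi(Oi-Pr)3 (1.3 equiv), −78 → −40 °C; 6 (anhydrous, 2 equiv), −78 °C; aq NH4Cl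
Reagents that add atoms: none
Why: Tandem cuprate conjugate addition/aldol (three-component coupling) in which Br–Li exchange and the Gilman cuprate keep the Z geometry, the propenyl group adds anti to the C4 isopropyl group, and the regiodefined enolate, moved to titanium (triisopropoxytitanium enolates are syn-selective even for cyclic E-enolates), attacks the non-enolisable aldehyde anti to the propenyl group to give the 2,3-trans syn-aldol (future C7a and C1).

**Step 3**
Reactants: 11 aldol adduct
Product: 12 (1R)-2,2-dimethoxy-1-[(1S,2R,3R)-6-methylidene-3-(propan-2-yl)-2-[(1Z)-prop-1-en-1-yl]cyclohexyl]ethan-1-ol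
Conditions: Zn, CH2Br2, TiCl4, THF (pre-formed at 0–5 °C); 11, CH2Cl2, 0 °C → rt
Reagents that add atoms: dibromomethane BrCBr
Why: Takai–Lombardo methylenation is non-basic, so the hindered β-hydroxy ketone becomes the exocyclic alkene without retro-aldol, elimination or epimerisation, and the free hydroxyl and the acetal are tolerated.

**Step 4**
Reactants: 12 homoallylic alcohol; 13 (2R)-2-methylbutanoic acid
Product: 14 (1R)-2,2-dimethoxy-1-[(1S,2R,3R)-6-methylidene-3-(propan-2-yl)-2-[(1Z)-prop-1-en-1-yl]cyclohexyl]ethyl (2R)-2-methylbutanoate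
Conditions: 13 (1.5 equiv), DCC (1.6 equiv), DMAP (0.2 equiv), CH2Cl2, 0 °C → rt
Reagents that add atoms: none
Why: Steglich esterification acylates the only hydroxyl with retention at the carbinol and at the acid α-centre, and the enantiopure acid lets material from the minor enantiomer of 4 be removed as a diastereomer.

**Step 5**
Reactants: 14 ester acetal
Product: 16 (1R)-2-(hydroxyimino)-1-[(1S,2R,3R)-6-methylidene-3-(propan-2-yl)-2-[(1Z)-prop-1-en-1-yl]cyclohexyl]ethyl (2R)-2-methylbutanoate (E/Z oxime mixture), via α-acyloxy aldehyde 15 (not isolated)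
Conditions: NH2OH·HCl (5 equiv), THF–H2O (3:1), 55 °C
Reagents that add atoms: hydroxylamine hydrochloride Cl.NO
Why: Acid-catalysed acetal hydrolysis with in situ oxime condensation, in which hydroxylamine hydrochloride supplies the acid and traps the aldehyde as it forms, limiting epimerisation at C1, while the pH is too low for hydroxylaminolysis of the ester.

**Step 6**
Reactants: 16 aldoxime
Product: 18 tricyclic isoxazoline (1R,3S,3aR,4R,7aS,1′S)-7-methylidene-4-(propan-2-yl)hydrindane in which C2 is C=N and N–O–C1′ closes a 5-methyl-2-isoxazoline fused at C2–C3 and O1 carries the (2R)-2-methylbutanoyl group, via nitrile oxide 17 (not isolated)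
Conditions: PhI(OAc)2 (1.2 equiv, slow addition), TFA (5 mol %), MeOH, 5 mM, 0 °C → rt
Reagents that add atoms: none
Why: Intramolecular nitrile oxide–alkene 1,3-dipolar cycloaddition of a 5-hexenyl-type nitrile oxide closes the trans-fused cyclopentane and the isoxazoline in one event; A(1,3) strain of the Z-propenyl group holds H-3a in the alkene plane, so the dipole tethered through C7a adds to the face that places C1′ cis to H-3a, and suprafacial addition to the Z-alkene gives the 1′S configuration.

**Step 7**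
Reactants: 18 tricyclic isoxazoline
Product: 19 (6S)-6-hydroxy derivative of 18 (axial allylic alcohol; 1R,3S,3aR,4R,6S,7aS,1′S)
Conditions: SeO2 (0.5 equiv), t-BuOOH (3 equiv), CH2Cl2, 0 °C → rt
Reagents that add atoms: tert-butyl hydroperoxide CC(C)(C)OO (terminal oxygen source); selenium dioxide O=[Se]=O (catalytic oxygen carrier)
Why: SeO2/t-BuOOH allylic hydroxylation (ene reaction, then [2,3]-sigmatropic shift) of the 1,1-disubstituted alkene goes to the ring CH2 rather than the ring-fusion CH and delivers oxygen axially, syn to H-7a, as in the 7α-hydroxylation of labd-8(17)-enes.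

**Step 8**
Reactants: 19 allylic alcohol; 20 (2E)-3-methylpent-2-enoic acid
Product: 21 (6S)-6-[(2E)-3-methylpent-2-enoyloxy] derivative of 18 (diester isoxazoline)
Conditions: 20 (2 equiv), DCC (2 equiv), DMAP (0.3 equiv), CH2Cl2, rt
Reagents that add atoms: none
Why: Steglich esterification of the single free hydroxyl with retention at C6, the 3,3-disubstituted acrylic acid keeping its E geometry under carbodiimide/DMAP activation.

**Step 9**
Reactants: 21 diester isoxazoline
Product: 23 (1R,3R,3aR,4R,6S,7aS)-3-[(1S)-1-hydroxyethyl]-7-methylidene-1-{[(2R)-2-methylbutanoyl]oxy}-2-oxo-4-(propan-2-yl)octahydro-1H-inden-6-yl (2E)-3-methylpent-2-enoate (target), via β-hydroxy imine 22 (not isolated)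
Conditions: Mo(CO)6 (1.2 equiv), MeCN–H2O (15:1), 80 °C
Reagents that add atoms: water O
Why: Reductive N–O cleavage of the 2-isoxazoline by Mo(CO)6 and hydrolysis of the resulting β-hydroxy imine unmask the β-hydroxy ketone without touching the alkenes, the esters or the α-acyloxy group, and no stereocentre is involved.

**Compound list**
1 | 3-methylbutanal (isovaleraldehyde) | CC(C)CC=O | starting material
2 | but-3-en-2-one (methyl vinyl ketone) | CC(=O)C=C | starting material
3 | (2R)-5-oxo-2-(propan-2-yl)hexanal (not isolated) | O=C[C@@H](C(C)C)CCC(C)=O | intermediate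
4 | (4R)-4-(propan-2-yl)cyclohex-2-en-1-one [(R)-cryptone] | O=C1C=C[C@@H](C(C)C)CC1 | intermediate
5 | (Z)-1-bromoprop-1-ene | C/C=C\Br | starting material
6 | 2,2-dimethoxyacetaldehyde | COC(OC)C=O | starting material
7 | (Z)-prop-1-enyllithium (not isolated) | C/C=C\[Li] | intermediate
8 | lithium bis[(Z)-prop-1-enyl]cuprate (not isolated) | C/C=C\[Cu-]/C=C\C.[Li+] | intermediate
9 | lithium (3R,4R)-4-(propan-2-yl)-3-[(1Z)-prop-1-en-1-yl]cyclohex-1-en-1-olate (not isolated) | [Li]OC1=C[C@H](/C=C\C)[C@@H](C(C)C)CC1 | intermediate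
10 | triisopropoxytitanium enolate corresponding to 9 (not isolated) | CC(C)O[Ti](OC(C)C)(OC(C)C)OC1=C[C@H](/C=C\C)[C@@H](C(C)C)CC1 | intermediate
11 | (2R,3R,4R)-2-[(1R)-1-hydroxy-2,2-dimethoxyethyl]-4-(propan-2-yl)-3-[(1Z)-prop-1-en-1-yl]cyclohexan-1-one | O=C1[C@@H]([C@@H](O)C(OC)OC)[C@H](/C=C\C)[C@@H](C(C)C)CC1 | intermediate
12 | (1R)-2,2-dimethoxy-1-[(1S,2R,3R)-6-methylidene-3-(propan-2-yl)-2-[(1Z)-prop-1-en-1-yl]cyclohexyl]ethan-1-ol | C=C1[C@@H]([C@@H](O)C(OC)OC)[C@H](/C=C\C)[C@@H](C(C)C)CC1 | intermediate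
13 | (2R)-2-methylbutanoic acid | CC[C@@H](C)C(=O)O | starting material
14 | (2R)-2-methylbutanoate ester of 12 | C=C1[C@@H]([C@@H](OC(=O)[C@H](C)CC)C(OC)OC)[C@H](/C=C\C)[C@@H](C(C)C)CC1 | intermediate
15 | (1R)-2-oxo-1-[(1S,2R,3R)-6-methylidene-3-(propan-2-yl)-2-[(1Z)-prop-1-en-1-yl]cyclohexyl]ethyl (2R)-2-methylbutanoate (not isolated) | C=C1[C@@H]([C@@H](OC(=O)[C@H](C)CC)C=O)[C@H](/C=C\C)[C@@H](C(C)C)CC1 | intermediate
16 | aldoxime of 15 (E/Z mixture) | C=C1[C@@H]([C@@H](OC(=O)[C@H](C)CC)C=NO)[C@H](/C=C\C)[C@@H](C(C)C)CC1 | intermediate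
17 | nitrile oxide from 16 (not isolated) | C=C1[C@@H]([C@@H](OC(=O)[C@H](C)CC)C#[N+][O-])[C@H](/C=C\C)[C@@H](C(C)C)CC1 | intermediate
18 | tricyclic isoxazoline (1R,3S,3aR,4R,7aS,1′S; hydrindane locants) | C=C1[C@@H]2[C@H]([C@@H]3[C@H](C)ON=C3[C@@H]2OC(=O)[C@H](C)CC)[C@@H](C(C)C)CC1 | intermediate
19 | (6S)-6-hydroxy tricyclic isoxazoline | C=C1[C@@H]2[C@H]([C@@H]3[C@H](C)ON=C3[C@@H]2OC(=O)[C@H](C)CC)[C@@H](C(C)C)C[C@@H]1O | intermediate
20 | (2E)-3-methylpent-2-enoic acid | CC/C(C)=C/C(=O)O | starting material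
21 | (6S)-6-[(2E)-3-methylpent-2-enoyloxy] tricyclic isoxazoline | C=C1[C@@H]2[C@H]([C@@H]3[C@H](C)ON=C3[C@@H]2OC(=O)[C@H](C)CC)[C@@H](C(C)C)C[C@@H]1OC(=O)/C=C(\C)CC | intermediate
22 | 2-imino analogue of 23 (β-hydroxy imine; not isolated) | C=C1[C@@H]2[C@H]([C@H]([C@H](C)O)C(=N)[C@@H]2OC(=O)[C@H](C)CC)[C@@H](C(C)C)C[C@@H]1OC(=O)/C=C(\C)CC | intermediate
23 | CNP0224363.1 (name as in step 9) | C=C1[C@@H]2[C@H]([C@H]([C@H](C)O)C(=O)[C@@H]2OC(=O)[C@H](C)CC)[C@@H](C(C)C)C[C@@H]1OC(=O)/C=C(\C)CC | target

**Totals**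
Total step count: 9. Longest linear sequence: 9 steps (1 and 2 to 23).

**Steps most likely to fail**

Step 2 (syn/anti ratio of the aldol at C1 and the efficiency of the one-flask coupling). The fallback sets out from 4 and comes back at 11. The same cuprate is added to 4 in the presence of TMSCl/Et3N and the enolate is isolated as trimethyl{[(3R,4R)-4-(propan-2-yl)-3-[(1Z)-prop-1-en-1-yl]cyclohex-1-en-1-yl]oxy}silane F1. F1 is then used in a lanthanide-triflate Mukaiyama aldol with the commercial aqueous solution of 6 (Yb(OTf)3 10 mol %, THF–H2O, rt). This runs through an open transition state that favours the syn adduct for cyclohexanone silyl enol ethers, and gives 11.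

Step 6 (dimerisation of the nitrile oxide or slow closure of the trans-fused ring). The fallback sets out from 16 and comes back at 18. Oxime 16 is heated (toluene, sealed tube, 160–180 °C) so that it tautomerises to the N–H nitrone and adds to the Z-propenyl group (intramolecular oxime–olefin cycloaddition). This gives the N-unsubstituted isoxazolidine analogue of 18 F2. N-chlorination and dehydrochlorination (NCS, CH2Cl2, 0 °C; then Et3N) restore the C=N bond and give 18.

Step 7 (over-oxidation, or the equatorial alcohol instead of the axial one). The fallback sets out from 18 and comes back at 21. The crude SeO2/t-BuOOH product is oxidised further with Dess–Martin periodinane to the 6-oxo tricyclic isoxazoline (α-methylene ketone) F3. Luche reduction (NaBH4, CeCl3·7H2O, MeOH, −78 °C, axial hydride attack) gives the equatorial (6R)-6-hydroxy tricyclic isoxazoline F4. Mitsunobu esterification of F4 with 20 (PPh3, DIAD, toluene, 0 °C) inverts C6 and gives 21 directly, so step 8 is not needed.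

**Further compounds**
F1 | step 2 | trimethyl{[(3R,4R)-4-(propan-2-yl)-3-[(1Z)-prop-1-en-1-yl]cyclohex-1-en-1-yl]oxy}silane | C[Si](C)(C)OC1=C[C@H](/C=C\C)[C@@H](C(C)C)CC1
F2 | step 6 | N-unsubstituted isoxazolidine analogue of 18 (C2 epimers) | C=C1[C@@H]2[C@H]([C@@H]3[C@H](C)ONC3[C@@H]2OC(=O)[C@H](C)CC)[C@@H](C(C)C)CC1
F3 | step 7 | 6-oxo tricyclic isoxazoline (α-methylene ketone) | C=C1[C@@H]2[C@H]([C@@H]3[C@H](C)ON=C3[C@@H]2OC(=O)[C@H](C)CC)[C@@H](C(C)C)CC1=O
F4 | step 7 | (6R)-6-hydroxy tricyclic isoxazoline (equatorial alcohol) | C=C1[C@@H]2[C@H]([C@@H]3[C@H](C)ON=C3[C@@H]2OC(=O)[C@H](C)CC)[C@@H](C(C)C)C[C@H]1O
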